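**Retrosynthetic overview**
- The C–C double bond two positions out from the ring-bearing Z alkene is cut by a Wittig reaction into a ring-bearing allylic phosphonium salt and a C12 ester aldehyde (from the symmetric C10 dialdehyde by mono-olefination); the ester is reduced last.
- The Z trisubstituted alkene comes from syn methyl-metalation of a propargylic alcohol, whose alkyne is attached to the ring carbon next to oxygen by alkynylation of the furanium ion of loliolide lactol.
- (−)-Loliolide comes from dehydrololiolide, which comes from methyl cuprate addition to a dienone lactone.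
- Key disconnection: the dienone lactone comes from an achiral para-quinol acid by enantioselective desymmetrising oxa-Michael lactonisation and dehydration; the para-quinol comes from oxidative dearomatisation of (4-hydroxy-2,6-dimethylphenyl)acetic acid, made from 3,5-dimethylphenol and glyoxylic acid.
- Ring order: the carbocycle is the phenol ring itself (dearomatised, never built); the oxygen ring is closed onto it as a lactone in the key step and carried through as lactone, lactol, then dihydrofuran.

Assumption: the SMILES is read literally, so the alkene next to the ring is Z (ring and chain cis; 12Z in the name of 20), all other alkenes are E, and the ring is (2R,6S,7aR).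

**Step 1**
Reactants: 1 3,5-dimethylphenol; 2 glyoxylic acid (monohydrate)
Product: 4 2-(4-hydroxy-2,6-dimethylphenyl)acetic acid, via mandelic acid 3 (not isolated)
Conditions: NaOH, H2O, 35 °C; then AcOH, H3PO2 (50% aq.), NaI (cat.), 100 °C
Reagents that add atoms: none
Why: Phenoxide para-hydroxyalkylation by glyoxylate (Friedel–Crafts type) gives the mandelic acid, whose benzylic C–OH is reduced in the same flask by HI regenerated with H3PO2, the para isomer being purified by crystallisation; no stereocentre remains.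

**Step 2**
Reactants: 4 2-(4-hydroxy-2,6-dimethylphenyl)acetic acid
Product: 5 2-(1-hydroxy-2,6-dimethyl-4-oxocyclohexa-2,5-dien-1-yl)acetic acid
Conditions: PhI(OAc)2, MeCN–H2O (4:1), 0 °C
Reagents that add atoms: water, O
Why: Oxidative dearomatisation with a hypervalent iodine reagent, in which water traps the phenoxenium ion at the substituted para carbon to give the achiral, mirror-symmetric para-quinol.

**Step 3**
Reactants: 5 2-(1-hydroxy-2,6-dimethyl-4-oxocyclohexa-2,5-dien-1-yl)acetic acid
Product: 7 (7aR)-4,7a-dimethyl-7,7a-dihydro-1-benzofuran-2,6-dione, via hydroxy lactone 6 (not isolated)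
Conditions: (R)-TRIP (10 mol%), 4 Å MS, PhMe, 30 °C; then Martin sulfurane, CH2Cl2, 0 °C
Reagents that add atoms: none
Why: Proposed new method: the chiral phosphoric acid hydrogen-bonds the dienone C=O and the CO2H and steers the carboxyl oxygen onto one of the two enantiotopic β-methyl enone carbons (5-exo-trig oxa-Michael, necessarily cis-fused, setting C7a as R; sense of induction assigned by analogy and checked at 9), after which Martin sulfurane dehydrates the tertiary 3a-OH toward its only β-hydrogens (C3) to lock the adduct as the dienone lactone; the closest known reaction type is chiral phosphoric acid-catalysed oxa-Michael desymmetrisation of para-quinol-type cyclohexadienones carrying alcohol tethers.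

**Step 4**
Reactants: 7 (7aR)-4,7a-dimethyl-7,7a-dihydro-1-benzofuran-2,6-dione
Product: 8 (7aR)-4,4,7a-trimethyl-5,7a-dihydro-1-benzofuran-2,6(4H,7H)-dione, (R)-dehydrololiolide
Conditions: Me2CuLi (from CuI, 2 MeLi), Et2O, −78 °C; aq. NH4Cl
Reagents that add atoms: lithium dimethylcuprate, [Li+].C[Cu-]C
Why: Cuprate 1,4-addition at C4, which is β to the ketone, whereas the other dienone terminus (C3) is the α-carbon of the butenolide and is electronically switched off as in muconate additions; the new quaternary carbon carries two methyls, so no stereocentre forms and C7a is untouched.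

**Step 5**
Reactants: 8 (R)-dehydrololiolide
Product: 9 (6S,7aR)-6-hydroxy-4,4,7a-trimethyl-5,6,7,7a-tetrahydro-1-benzofuran-2(4H)-one, (−)-loliolide
Conditions: LiBH(s-Bu)3, THF, −78 °C; aq. NH4Cl
Reagents that add atoms: none
Why: Diastereoselective ketone reduction in which the syn-axial methyls at C4 and C7a block axial attack, so the bulky hydride enters equatorially and gives the axial 6S alcohol cis to the angular methyl (identity and ee checked against natural loliolide, upgraded by recrystallisation).

**Step 6**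
Reactants: 9 (−)-loliolide
Product: 10 (6S,7aR)-4,4,7a-trimethyl-2,4,5,6,7,7a-hexahydro-1-benzofuran-2,6-diol (C2 epimer mixture)
Conditions: i-Bu2AlH (2.2 equiv), CH2Cl2, −78 °C; Rochelle salt
Reagents that add atoms: none
Why: Partial reduction of the butenolide to the lactol, the tetrahedral aluminate surviving at −78 °C until work-up; the C2 epimer mixture is erased in the next step.

**Step 7**
Reactants: 10 the lactol; 11 trimethyl(prop-2-yn-1-yloxy)silane
Product: 12 (2R,6S,7aR)-2-(3-hydroxyprop-1-yn-1-yl)-4,4,7a-trimethyl-2,4,5,6,7,7a-hexahydro-1-benzofuran-6-ol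
Conditions: Cu(MeCN)4PF6 (10 mol%), Ph-PyBox (12 mol%; the matched enantiomer), TMSOTf (3.2 equiv), i-Pr2NEt, Et2O, −30 °C; then K2CO3, MeOH
Reagents that add atoms: none
Why: Proposed new method: TMSOTf silylates and ionises the lactol to a 5,5-disubstituted 2H-furanium ion (it cannot aromatise because C7a is quaternary), and the chiral copper–PyBox acetylide adds at C2 on the face anti to the angular methyl, catalyst control reinforcing the weak substrate bias to set C2 as R (ligand enantiomer to be chosen so that this epimer dominates); the closest known reaction type is copper/PyBox-catalysed enantioselective alkynylation of isochroman and chromene acetals.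

**Step 8**
Reactants: 12 the propargylic alcohol
Product: 13 (2Z)-3-[(2R,6S,7aR)-6-hydroxy-4,4,7a-trimethyl-2,4,5,6,7,7a-hexahydro-1-benzofuran-2-yl]but-2-en-1-ol
Conditions: MeMgBr (4 equiv), Fe(acac)3 (15 mol%), THF, −40 → 0 °C; aq. NH4Cl
Reagents that add atoms: methylmagnesium bromide, C[Mg]Br
Why: Alkoxide-directed iron-catalysed syn-carbomagnesiation of the propargylic alcohol places CH3 on the distal alkyne carbon and Mg (then H) on the proximal one, so the ring carbon and CH2OH end up cis, which is the required Z trisubstituted alkene.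

**Step 9**
Reactants: 13 the Z allylic alcohol
Product: 15 [(2Z)-3-[(2R,6S,7aR)-6-hydroxy-4,4,7a-trimethyl-2,4,5,6,7,7a-hexahydro-1-benzofuran-2-yl]but-2-en-1-yl]triphenylphosphonium bromide, via allylic bromide 14 (not isolated)
Conditions: CBr4 (1.05 equiv), PPh3 (2.2 equiv), CH2Cl2, −20 °C → rt
Reagents that add atoms: tetrabromomethane, BrC(Br)(Br)Br; triphenylphosphine, c1ccc(cc1)P(c1ccccc1)c1ccccc1
Why: Appel bromination of the primary allylic alcohol followed by SN2 quaternisation with the second equivalent of PPh3, both under neutral conditions so that neither the Z alkene nor the acid-labile C2 ether stereocentre is disturbed.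

**Step 10**
Reactants: 16 (2E,4E,6E)-2,7-dimethylocta-2,4,6-trienedial (3 equiv); 17 triethyl phosphonoacetate
Product: 18 ethyl (2E,4E,6E,8E)-4,9-dimethyl-10-oxodeca-2,4,6,8-tetraenoate
Conditions: NaH, THF, 0 °C
Reagents that add atoms: none
Why: Horner–Wadsworth–Emmons mono-olefination of the symmetric dialdehyde used in excess, the stabilised phosphonate giving the 2E ester.

**Step 11**
Reactants: 15 the phosphonium bromide; 18 the ester aldehyde
Product: 19 ethyl (2E,4E,6E,8E,10E,12Z)-13-[(2R,6S,7aR)-6-hydroxy-4,4,7a-trimethyl-2,4,5,6,7,7a-hexahydro-1-benzofuran-2-yl]-4,9-dimethyltetradeca-2,4,6,8,10,12-hexaenoate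
Conditions: NaOEt, EtOH–CH2Cl2, 0 °C → rt
Reagents that add atoms: none
Why: Wittig reaction of the allylic ylide with the polyenal, as in phosphonium salt plus dialdehyde carotenoid couplings, which keeps the Z geometry of the ylide partner and gives mainly the 10E alkene (the minor hindered 10Z isomer is removed by chromatography or crystallisation).

**Step 12**
Reactants: 19 the hexaenoate
Product: 20 (2E,4E,6E,8E,10E,12Z)-13-[(2R,6S,7aR)-6-hydroxy-4,4,7a-trimethyl-2,4,5,6,7,7a-hexahydro-1-benzofuran-2-yl]-4,9-dimethyltetradeca-2,4,6,8,10,12-hexaen-1-ol (target)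
Conditions: i-Bu2AlH (3.5 equiv), CH2Cl2, −78 °C; Rochelle salt
Reagents that add atoms: none
Why: 1,2-Reduction of the conjugated ester to the primary allylic alcohol, touching no stereocentre or alkene.

**Compound list**
1 | 3,5-dimethylphenol | Cc1cc(C)cc(O)c1 | starting material
2 | glyoxylic acid | O=CC(=O)O | starting material
3 | 2-hydroxy-2-(4-hydroxy-2,6-dimethylphenyl)acetic acid (racemic) | Cc1cc(O)cc(C)c1C(O)C(=O)O | intermediate
4 | 2-(4-hydroxy-2,6-dimethylphenyl)acetic acid | Cc1cc(O)cc(C)c1CC(=O)O | intermediate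
5 | 2-(1-hydroxy-2,6-dimethyl-4-oxocyclohexa-2,5-dien-1-yl)acetic acid | CC1=CC(=O)C=C(C)C1(O)CC(=O)O | intermediate
6 | (3aR,7aR)-3a-hydroxy-4,7a-dimethyl-3,3a,7,7a-tetrahydro-1-benzofuran-2,6-dione | CC1=CC(=O)C[C@@]2(C)OC(=O)C[C@@]12O | intermediate
7 | (7aR)-4,7a-dimethyl-7,7a-dihydro-1-benzofuran-2,6-dione | CC1=CC(=O)C[C@@]2(C)OC(=O)C=C12 | intermediate
8 | (7aR)-4,4,7a-trimethyl-5,7a-dihydro-1-benzofuran-2,6(4H,7H)-dione | CC1(C)CC(=O)C[C@@]2(C)OC(=O)C=C12 | intermediate
9 | (6S,7aR)-6-hydroxy-4,4,7a-trimethyl-5,6,7,7a-tetrahydro-1-benzofuran-2(4H)-one | CC1(C)C[C@H](O)C[C@@]2(C)OC(=O)C=C12 | intermediate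
10 | (6S,7aR)-4,4,7a-trimethyl-2,4,5,6,7,7a-hexahydro-1-benzofuran-2,6-diol | CC1(C)C[C@H](O)C[C@@]2(C)OC(O)C=C12 | intermediate
11 | trimethyl(prop-2-yn-1-yloxy)silane | C#CCO[Si](C)(C)C | starting material
12 | (2R,6S,7aR)-2-(3-hydroxyprop-1-yn-1-yl)-4,4,7a-trimethyl-2,4,5,6,7,7a-hexahydro-1-benzofuran-6-ol | OCC#C[C@H]1C=C2C(C)(C)C[C@H](O)C[C@@]2(C)O1 | intermediate
13 | (2Z)-3-[(2R,6S,7aR)-6-hydroxy-4,4,7a-trimethyl-2,4,5,6,7,7a-hexahydro-1-benzofuran-2-yl]but-2-en-1-ol | C/C(=C/CO)[C@H]1C=C2C(C)(C)C[C@H](O)C[C@@]2(C)O1 | intermediate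
14 | (2R,6S,7aR)-2-[(2Z)-4-bromobut-2-en-2-yl]-4,4,7a-trimethyl-2,4,5,6,7,7a-hexahydro-1-benzofuran-6-ol | C/C(=C/CBr)[C@H]1C=C2C(C)(C)C[C@H](O)C[C@@]2(C)O1 | intermediate
15 | [(2Z)-3-[(2R,6S,7aR)-6-hydroxy-4,4,7a-trimethyl-2,4,5,6,7,7a-hexahydro-1-benzofuran-2-yl]but-2-en-1-yl]triphenylphosphonium bromide | C/C(=C/C[P+](c1ccccc1)(c1ccccc1)c1ccccc1)[C@H]1C=C2C(C)(C)C[C@H](O)C[C@@]2(C)O1.[Br-] | intermediate
16 | (2E,4E,6E)-2,7-dimethylocta-2,4,6-trienedial | O=C/C(C)=C/C=C/C=C(C)/C=O | starting material
17 | triethyl phosphonoacetate | CCOC(=O)CP(=O)(OCC)OCC | starting material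
18 | ethyl (2E,4E,6E,8E)-4,9-dimethyl-10-oxodeca-2,4,6,8-tetraenoate | CCOC(=O)/C=C/C(C)=C/C=C/C=C(C)/C=O | intermediate
19 | ethyl (2E,4E,6E,8E,10E,12Z)-13-[(2R,6S,7aR)-6-hydroxy-4,4,7a-trimethyl-2,4,5,6,7,7a-hexahydro-1-benzofuran-2-yl]-4,9-dimethyltetradeca-2,4,6,8,10,12-hexaenoate | C/C(=C/C=C/C(C)=C/C=C/C=C(C)/C=C/C(=O)OCC)[C@H]1C=C2C(C)(C)C[C@H](O)C[C@@]2(C)O1 | intermediate
20 | (2E,4E,6E,8E,10E,12Z)-13-[(2R,6S,7aR)-6-hydroxy-4,4,7a-trimethyl-2,4,5,6,7,7a-hexahydro-1-benzofuran-2-yl]-4,9-dimethyltetradeca-2,4,6,8,10,12-hexaen-1-ol | C/C(=C/C=C/C(C)=C/C=C/C=C(C)/C=C/CO)[C@H]1C=C2C(C)(C)C[C@H](O)C[C@@]2(C)O1 | target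

**Totals**
Total step count: 12. Longest linear sequence: 11 (steps 1–9, 11, 12).

**Three steps most likely to fail**

Step 3 is the least precedented step. A carboxylic acid is a weaker and more reversible oxa-Michael donor than an alcohol, the acceptor carbon already bears a methyl group, and 7 can racemise by retro-addition if base is present. The fallback sets out from 4 and moves the desymmetrisation to the alcohol oxidation level, where the phosphoric-acid oxa-Michael reaction of para-quinols is established. BH3·SMe2 reduces 4 to 4-(2-hydroxyethyl)-3,5-dimethylphenol F1. PhI(OAc)2 in aqueous MeCN gives 4-hydroxy-4-(2-hydroxyethyl)-3,5-dimethylcyclohexa-2,5-dien-1-one F2. The chiral phosphoric acid closes it to (3aR,7aR)-3a-hydroxy-4,7a-dimethyl-2,3,3a,7a-tetrahydro-1-benzofuran-6(7H)-one F3. Martin sulfurane gives (7aR)-4,7a-dimethyl-7,7a-dihydro-1-benzofuran-6(2H)-one F4. MeMgBr with copper thiophene-2-carboxylate and an N-heterocyclic carbene ligand (1,4-selective on β-alkenyl enones) gives (7aR)-4,4,7a-trimethyl-4,5,7,7a-tetrahydro-1-benzofuran-6(2H)-one F5. Allylic oxidation of the O–CH2 group with CrO3 and 3,5-dimethylpyrazole then gives the butenolide, and the route is rejoined at 8.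

Step 4 may fail because 7 can reopen to a quinone methide and re-aromatise, or the cuprate may add at the wrong terminus. The fallback sets out from 6, which is isolated after the phosphoric-acid stage instead of being dehydrated in the flask. The methyl group is then delivered from the neighbouring tertiary aluminium alkoxide with Me3Al (CH2Cl2, −78 → 0 °C; hydroxyl-directed conjugate methylation as known for para-quinols). This gives (3aR,7aR)-3a-hydroxy-4,4,7a-trimethylhexahydro-1-benzofuran-2,6-dione F6, which Martin sulfurane dehydrates to 8.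

Step 7 may fail because the planar furanium ion has only a weak intrinsic facial bias and the catalyst class has so far been shown only on benzo-fused oxocarbenium ions. The fallback sets out from 10 and gives up catalyst control. The same alkynylation is run with CuI and no chiral ligand, giving 12 together with its C2 epimer (2S,6S,7aR)-2-(3-hydroxyprop-1-yn-1-yl)-4,4,7a-trimethyl-2,4,5,6,7,7a-hexahydro-1-benzofuran-6-ol F7. The epimers are separated by preparative HPLC. F7 is re-equilibrated with catalytic pyridinium p-toluenesulfonate (ionisation and re-closure of the C2–O bond) and recycled, coming back to the route at 12.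

**Further compounds**
F1 | step 3 | 4-(2-hydroxyethyl)-3,5-dimethylphenol | Cc1cc(O)cc(C)c1CCO
F2 | step 3 | 4-hydroxy-4-(2-hydroxyethyl)-3,5-dimethylcyclohexa-2,5-dien-1-one | CC1=CC(=O)C=C(C)C1(O)CCO
F3 | step 3 | (3aR,7aR)-3a-hydroxy-4,7a-dimethyl-2,3,3a,7a-tetrahydro-1-benzofuran-6(7H)-one | CC1=CC(=O)C[C@@]2(C)OCC[C@@]12O
F4 | step 3 | (7aR)-4,7a-dimethyl-7,7a-dihydro-1-benzofuran-6(2H)-one | CC1=CC(=O)C[C@@]2(C)OCC=C12
F5 | step 3 | (7aR)-4,4,7a-trimethyl-4,5,7,7a-tetrahydro-1-benzofuran-6(2H)-one | CC1(C)CC(=O)C[C@@]2(C)OCC=C12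
F6 | step 4 | (3aR,7aR)-3a-hydroxy-4,4,7a-trimethylhexahydro-1-benzofuran-2,6-dione | CC1(C)CC(=O)C[C@@]2(C)OC(=O)C[C@@]12O
F7 | step 7 | (2S,6S,7aR)-2-(3-hydroxyprop-1-yn-1-yl)-4,4,7a-trimethyl-2,4,5,6,7,7a-hexahydro-1-benzofuran-6-ol | OCC#C[C@@H]1C=C2C(C)(C)C[C@H](O)C[C@@]2(C)O1
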